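## Retrosynthetic overview

1. Target 21 ⇐ ten-membered hydroxy dienone 15 by four late moves: OH-directed 4,5-epoxidation, angeloylation at O3, chelate-controlled reduction of the C9 ketone, and vanadium-directed 1,10-epoxidation.
2. 15 ⇐ cyclohexanone 11 by a photochemical four-atom ring expansion: a vinyl radical closes C9–C10 (transient cyclohexene, ring B), the C4–C9 bond of ring A breaks, and loss of PhS• gives C4=C5.
3. 11 ⇐ 6-senecioyloxycarvone 9 + 4-iodopent-3-enal 4 by thiolate conjugate addition–aldol (C3–C4 bond, C3 set).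
4. 9 ⇐ (S)-carvone 5 by α'-hydroxylation and Mitsunobu inversion with senecioic acid (C8 set); 4 ⇐ pent-3-yn-1-ol 1.
5. Ring order: ring A (bought with carvone) → ring B (transient) → ten-membered carbocycle → 4,5-oxirane → 1,10-oxirane.

Assumption: positions follow germacrane numbering (ring C1–C10, isopropenyl C11–C13 on C7, C14 on C10, C15 on C4), also for the carvone-derived intermediates (carvone C1/C2/C3/C4/C5/C6 = C9/C4/C5/C6/C7/C8).

## Route

Step 1
Reactants: 1 pent-3-yn-1-ol
Product: 3 (E)-4-iodopent-3-en-1-ol, via alkenylzirconocene 2 (not isolated)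
Conditions: Cp2Zr(H)Cl (2.2 equiv), THF, 0 °C to rt; then I2, 0 °C
Reagents that add atoms: iodine, II
Why: Hydrozirconation (syn addition, zirconium settling on the less hindered methyl-bearing alkyne carbon) and iodinolysis with retention give the 4-iodoalkene; its E/Z purity is irrelevant later because the derived vinyl radical inverts.

Step 2
Reactants: 3 (E)-4-iodopent-3-en-1-ol
Product: 4 (E)-4-iodopent-3-enal
Conditions: Dess–Martin periodinane, NaHCO3, CH2Cl2, 0 °C; used crude at once
Reagents that add atoms: none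
Why: Buffered Dess–Martin oxidation of a primary alcohol gives the β,γ-unsaturated aldehyde without base-induced double-bond migration.

Step 3
Reactants: 5 (S)-(+)-carvone
Product: 7 (5R,6R)-6-hydroxy-2-methyl-5-(prop-1-en-2-yl)cyclohex-2-en-1-one, via potassium dienolate 6 (not isolated)
Conditions: KN(SiMe3)2, THF, −78 °C; (±)-2-(phenylsulfonyl)-3-phenyloxaziridine, −78 °C; AcOH quench
Reagents that add atoms: 2-(phenylsulfonyl)-3-phenyloxaziridine, O=S(=O)(N1OC1c1ccccc1)c1ccccc1
Why: Kinetic α'-deprotonation gives the cross-conjugated dienolate, and Davis enolate hydroxylation (racemic oxaziridine as a plain oxygen source) occurs anti to the adjacent isopropenyl group, placing the C8 oxygen trans to C7.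

Step 4
Reactants: 7 (5R,6R)-6-hydroxy-2-methyl-5-(prop-1-en-2-yl)cyclohex-2-en-1-one; 8 3-methylbut-2-enoic acid (senecioic acid)
Product: 9 (1S,6R)-3-methyl-2-oxo-6-(prop-1-en-2-yl)cyclohex-3-en-1-yl 3-methylbut-2-enoate
Conditions: PPh3, DIAD, THF, 0 °C to rt
Reagents that add atoms: none
Why: Mitsunobu esterification is an SN2 displacement (helped by the adjacent carbonyl) that installs the senecioate with inversion, giving the required cis C7/C8 relationship (8S).

Step 5
Reactants: 9 (1S,6R)-3-methyl-2-oxo-6-(prop-1-en-2-yl)cyclohex-3-en-1-yl 3-methylbut-2-enoate; 4 (E)-4-iodopent-3-enal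
Product: 11 (1S,3S,4S,6R)-3-[(1S,3E)-1-hydroxy-4-iodopent-3-en-1-yl]-3-methyl-2-oxo-4-(phenylsulfanyl)-6-(prop-1-en-2-yl)cyclohexyl 3-methylbut-2-enoate, via aluminium enolate 10 (not isolated)
Conditions: Me2AlSPh (from Me3Al + PhSH, 1.2 equiv), CH2Cl2–THF, −78 °C; then 4, −78 °C; aq. potassium sodium tartrate
Reagents that add atoms: dimethylaluminium benzenethiolate, C[Al](C)Sc1ccccc1
Why: In this Nozaki-type thiolate conjugate addition–aldol, PhS adds axially at C5 anti to isopropenyl and enolate 10 then adds to the aldehyde anti to the axial PhS through a closed chair transition state with the aldehyde chain equatorial, which gives the 3S carbinol (the C4 and C5 centres are sacrificial).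

Step 6
Reactants: 11 (tandem adduct)
Product: 15 (3S,7R,8S)-3-hydroxy-9-oxogermacra-1(10)Z,4Z,11-trien-8-yl 3-methylbut-2-enoate, via vinyl radical 12 (not isolated), via alkoxyl radical 13 (not isolated), via tertiary radical 14 (not isolated)
Conditions: (Bu3Sn)2 (1.1 equiv), hν (sunlamp, Pyrex), degassed PhH, 0.01 M, 25 °C
Reagents that add atoms: none
Why: Proposed new method: a photo-initiated vinyl-radical Dowd–Beckwith-type four-atom ring expansion ended by β-elimination of a thiyl radical — Bu3Sn• (from ditin photolysis) abstracts iodine, the rapidly inverting vinyl radical 12 attacks the C9 carbonyl carbon through a six-membered transition state to form the C9–C10 bond and alkoxyl radical 13, β-scission of the congested C4–C9 bond gives the ten-membered enone radical 14, which expels PhS• to form C4=C5, and PhS• regenerates Bu3Sn• from the ditin while its reversible addition equilibrates the new alkene to the ring-favoured Z isomer (C1=C10 is Z because it was made inside a six-membered ring; C3, C7, C8 are untouched); the closest known reactions are the Dowd–Beckwith ring expansion (alkyl radical addition to a ketone carbonyl, then β-scission) and β-sulfanyl radical fragmentation, which have not been combined or run with vinyl radicals.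

Step 7
Reactants: 15 (ten-membered hydroxy dienone)
Product: 16 (3S,4R,5S,7R,8S)-4,5-epoxy-3-hydroxy-9-oxogermacra-1(10)Z,11-dien-8-yl 3-methylbut-2-enoate (oxirane anti to 3-OH)
Conditions: mCPBA (1.05 equiv), NaHCO3, CH2Cl2, −20 to 0 °C
Reagents that add atoms: 3-chloroperbenzoic acid, OOC(=O)c1cccc(Cl)c1
Why: Hydrogen-bond-directed peracid epoxidation of a medium-ring cis-allylic alcohol delivers oxygen to the face away from the hydroxyl (trans-epoxy alcohol), so the 4,5-oxirane forms anti to 3-OH; the enone and enoate double bonds are inert, the directed trisubstituted alkene outpaces isopropenyl, and any transannular hemiketal of 15 reacts through its open form.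

Step 8
Reactants: 16 (epoxy alcohol); 17 (Z)-2-methylbut-2-enoic acid (angelic acid)
Product: 19 (3S,4S,5S,7R,8S)-3-angeloyloxy-4,5-epoxy-9-oxogermacra-1(10)Z,11-dien-8-yl 3-methylbut-2-enoate, via mixed anhydride 18 (not isolated)
Conditions: 17, 2,4,6-trichlorobenzoyl chloride, Et3N, PhMe, rt; then 16, 60 °C (no DMAP)
Reagents that add atoms: none
Why: Yamaguchi esterification through the preformed mixed anhydride, without a nucleophilic catalyst, acylates the hindered carbinol while keeping the Z geometry of the angelate; no stereocentre is touched.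

Step 9
Reactants: 19 (epoxy angelate enone)
Product: 20 (3S,4S,5S,7R,8S,9R)-3-angeloyloxy-4,5-epoxy-9-hydroxygermacra-1(10)Z,11-dien-8-yl 3-methylbut-2-enoate
Conditions: Zn(BH4)2, Et2O, −40 to −20 °C
Reagents that add atoms: none
Why: Chelation-controlled 1,2-reduction (zinc bridging the ketone and the C8 ester carbonyl, Cram-chelate model) delivers hydride from the side away from C7 and gives the 8,9-cis hydroxy ester.

Step 10
Reactants: 20 (allylic alcohol)
Product: 21 (1R,3S,4S,5S,7R,8S,9S,10S)-3-angeloyloxy-1,10:4,5-diepoxy-9-hydroxygermacr-11-en-8-yl 3-methylbut-2-enoate (CNP0320216.1)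
Conditions: VO(acac)2 (5 mol %), t-BuOOH, CH2Cl2, 0 °C
Reagents that add atoms: tert-butyl hydroperoxide, CC(C)(C)OO
Why: Vanadium-catalysed hydroxyl-directed epoxidation touches only the allylic-alcohol double bond and, for medium-ring cis-allylic alcohols, delivers oxygen syn to the hydroxyl, giving the 1,10-oxirane cis to 9-OH.

## Compound list

1 | pent-3-yn-1-ol | CC#CCCO | starting material
2 | alkenylzirconocene chloride (zirconium alkoxide form) | C/C(=C\CCO[Zr](Cl)(C1C=CC=C1)C1C=CC=C1)[Zr](Cl)(C1C=CC=C1)C1C=CC=C1 | intermediate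
3 | (E)-4-iodopent-3-en-1-ol | C/C(I)=C\CCO | intermediate
4 | (E)-4-iodopent-3-enal | C/C(I)=C\CC=O | intermediate
5 | (S)-(+)-carvone | CC1=CC[C@@H](CC1=O)C(C)=C | starting material
6 | potassium cross-conjugated dienolate of carvone | CC1=CC[C@H](C(C)=C)C=C1[O-].[K+] | intermediate
7 | (5R,6R)-6-hydroxy-2-methyl-5-(prop-1-en-2-yl)cyclohex-2-en-1-one | CC1=CC[C@H](C(C)=C)[C@@H](O)C1=O | intermediate
8 | 3-methylbut-2-enoic acid (senecioic acid) | CC(C)=CC(=O)O | starting material
9 | (1S,6R)-3-methyl-2-oxo-6-(prop-1-en-2-yl)cyclohex-3-en-1-yl 3-methylbut-2-enoate | CC1=CC[C@H](C(C)=C)[C@H](OC(=O)C=C(C)C)C1=O | intermediate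
10 | dimethylaluminium enolate after PhS addition (C4=C9 enolate) | CC1=C(O[Al](C)C)[C@@H](OC(=O)C=C(C)C)[C@@H](C(C)=C)C[C@@H]1Sc2ccccc2 | intermediate
11 | (1S,3S,4S,6R)-3-[(1S,3E)-1-hydroxy-4-iodopent-3-en-1-yl]-3-methyl-2-oxo-4-(phenylsulfanyl)-6-(prop-1-en-2-yl)cyclohexyl 3-methylbut-2-enoate | C[C@@]1([C@@H](O)C/C=C(\C)I)[C@@H](Sc2ccccc2)C[C@H](C(C)=C)[C@H](OC(=O)C=C(C)C)C1=O | intermediate
12 | C10 vinyl radical from 11 | C[C@@]1([C@@H](O)CC=[C]C)[C@@H](Sc2ccccc2)C[C@H](C(C)=C)[C@H](OC(=O)C=C(C)C)C1=O | intermediate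
13 | cis-fused bicyclic C9 alkoxyl radical (rings A and B) | C[C@@]1([C@@H](O)CC=C2C)[C@@H](Sc3ccccc3)C[C@H](C(C)=C)[C@H](OC(=O)C=C(C)C)[C@@]12[O] | intermediate
14 | ring-opened ten-membered C4 tertiary radical | C=C(C)[C@H]1C[C@H](Sc2ccccc2)[C](C)[C@@H](O)C/C=C(C)\C(=O)[C@H]1OC(=O)C=C(C)C | intermediate
15 | (3S,7R,8S)-3-hydroxy-9-oxogermacra-1(10)Z,4Z,11-trien-8-yl 3-methylbut-2-enoate | C=C(C)[C@H]1C/C=C(C)\[C@@H](O)C/C=C(C)\C(=O)[C@H]1OC(=O)C=C(C)C | intermediate
16 | (3S,4R,5S,7R,8S)-4,5-epoxy-3-hydroxy-9-oxogermacra-1(10)Z,11-dien-8-yl 3-methylbut-2-enoate | C=C(C)[C@H]1C[C@@H]2O[C@]2(C)[C@@H](O)C/C=C(C)\C(=O)[C@H]1OC(=O)C=C(C)C | intermediate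
17 | (Z)-2-methylbut-2-enoic acid (angelic acid) | C/C=C(/C)C(=O)O | starting material
18 | angelic 2,4,6-trichlorobenzoic anhydride | C/C=C(/C)C(=O)OC(=O)c1c(Cl)cc(Cl)cc1Cl | intermediate
19 | (3S,4S,5S,7R,8S)-3-angeloyloxy-4,5-epoxy-9-oxogermacra-1(10)Z,11-dien-8-yl 3-methylbut-2-enoate | C=C(C)[C@H]1C[C@@H]2O[C@]2(C)[C@@H](OC(=O)/C(C)=C\C)C/C=C(C)\C(=O)[C@H]1OC(=O)C=C(C)C | intermediate
20 | (3S,4S,5S,7R,8S,9R)-3-angeloyloxy-4,5-epoxy-9-hydroxygermacra-1(10)Z,11-dien-8-yl 3-methylbut-2-enoate | C=C(C)[C@H]1C[C@@H]2O[C@]2(C)[C@@H](OC(=O)/C(C)=C\C)C/C=C(C)\[C@@H](O)[C@H]1OC(=O)C=C(C)C | intermediate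
21 | (1R,3S,4S,5S,7R,8S,9S,10S)-3-angeloyloxy-1,10:4,5-diepoxy-9-hydroxygermacr-11-en-8-yl 3-methylbut-2-enoate (CNP0320216.1) | C=C(C)[C@H]1C[C@@H]2O[C@]2(C)[C@@H](OC(=O)/C(C)=C\C)C[C@H]2O[C@@]2(C)[C@@H](O)[C@H]1OC(=O)C=C(C)C | target

## Step count and risks

Total step count: 10. Longest linear sequence: 8 (steps 3–10 from 5); the aldehyde branch is steps 1–2.

Steps most likely to fail:

- **Step 6 (the proposed new ring expansion).** The alkoxyl radical could instead cleave toward C8, the vinyl radical could be quenched before it reaches the carbonyl, or the 4E isomer could persist.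

- **Step 5 (thiolate conjugate addition–aldol).** It builds a quaternary centre with a sensitive β,γ-unsaturated aldehyde, and the C3 selectivity rests on the closed transition state. The fallback sets out from 9 and returns at 11. Conjugate addition of PhSSiMe3 (cat. Bu4NF, THF, −78 °C) gives the trimethylsilyl enol ether F1, which is isolated and combined with 4 in a Mukaiyama aldol reaction (TiCl4, CH2Cl2, −78 °C); any C3 epimer is removed by chromatography at 11.

- **Step 9 (C9 reduction).** An α-acyloxy group chelates weakly, so Felkin–Anh delivery could give the 9-epimer. The fallback sets out from 19 and returns at 20. A non-chelating Luche reduction (NaBH4, CeCl3·7H2O, MeOH, −78 °C) gives the 9-epimeric alcohol F2. A Mitsunobu reaction with formic acid (PPh3, DIAD) inverts C9 to the formate F3, and selective methanolysis of the formate (KHCO3, MeOH, 0 °C) gives 20.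

Further compounds
F1 | step 5 | trimethylsilyl enol ether of the 5-phenylsulfanyl ketone (C4=C9) | CC1=C(O[Si](C)(C)C)[C@@H](OC(=O)C=C(C)C)[C@@H](C(C)=C)C[C@@H]1Sc2ccccc2
F2 | step 9 | 9-epimer of 20 | C=C(C)[C@H]1C[C@@H]2O[C@]2(C)[C@@H](OC(=O)/C(C)=C\C)C/C=C(C)\[C@H](O)[C@H]1OC(=O)C=C(C)C
F3 | step 9 | 9-O-formate of 20 | C=C(C)[C@H]1C[C@@H]2O[C@]2(C)[C@@H](OC(=O)/C(C)=C\C)C/C=C(C)\[C@@H](OC=O)[C@H]1OC(=O)C=C(C)C
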